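The runs come from a simulation for an exercise, noise included.

I wanted the substrate and the target in the flask at 5.0 h, and I had the east run of that same flask to go on.

the same everywhere: substrate 1.5 M; coupling partner 1.42 M; catalyst 30 mM
- east: the very flask that is asked about, followed so far
- flask: time 5.0 h

- east (time / min: target / %, substrate / %): 12.0: 0, 99; 25.0: 2, 89; 40.0: 3, 84; 50.0: 2, 81; 60.0: 1, 78; 80.0: 4, 70; 90.0: 2, 69

(standard deviation of a reading: 2 percentage points)



- the target in the flask at 5.0 h, as a percentage of the substrate charged
- the substrate in the flask at 5.0 h, as a percentage of the substrate charged

1. I began with the main step, substrate lost at fixed [catalyst], pseudo-first-order, so log [substrate] falls on a straight line. From 69% left at 90.0 min I read 0.107 h⁻¹. This is the decade rate, the powers of ten of [substrate] lost per hour. Over 5.0 h it gave 0.535 decades, so 29.2% substrate.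

2. Then I added a second step, from the lost substrate on to target. I assumed target rises with the square of time, which from 2% at 90.0 min gave 22.2%. That reading is no larger than its scatter of 2 percentage points, so this figure is rough.

3. Last, I let the feed slow. My lost substrate at 5.0 h was 71.0%, less than the 103% of a straight line. Scaling by that ratio gave 15.3% target.

The forecast said 30% substrate and 12% target, noting that “most of the consumed material sits in something unobserved”. My target of 15.3% stood higher than its figure.

The flask gave 25.4% substrate and 13.9% target, and the forecast held. Intermediate in the flask stood at 48.0%, more than the target. The flask lost 0.595 decades of substrate, against 0.535 from the decade rate.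

    substrate + target → side product (k = 0.350 M⁻¹ h⁻¹)
    substrate + catalyst → catalyst + intermediate (k = 8.10 M⁻¹ h⁻¹)
    coupling partner + catalyst + intermediate → catalyst + target (k = 3.20 M⁻² h⁻¹)

For the neighbour with 0.012 M catalyst, I scaled the decade rate with [catalyst], to 0.0430 h⁻¹. That gave 0.215 decades, so 61.0% substrate at 5.0 h. The computed neighbour held 59.7% substrate at 5.0 h.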